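**Assumption:** the target has no stereocentre and no stereogenic double bond, so it is achiral and there is no enantiomer to control. The one transient stereocentre (the carbinol in 9) is made racemic and removed in step 5. The route is a paper design built on standard reactions and has not been run.

**Retrosynthetic overview**
- No ring is formed: all three benzene rings are bought, and the central ring comes from 3-hydroxy-5-methoxybenzaldehyde with OMe and OH already differentiated.
- Last disconnection: the ArCH2Ar bridge, from a doubly benzylic carbinol by ionic hydrogenation with simultaneous loss of both MOM groups.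
- The carbinol comes from directed ortho-metalation at the CH flanked by OMe and OMOM, then addition to 4-(methoxymethoxy)benzaldehyde.
- The CH2CH2 bridge comes from Wittig olefination with the ylide of (2-hydroxybenzyl)triphenylphosphonium bromide, then hydrogenation.
- Order of assembly: central ring + 2-hydroxyphenyl ring first (C2 bridge), then the 4-hydroxyphenyl ring (C1 bridge).

**Step 1**
Reactants: 1 3-hydroxy-5-methoxybenzaldehyde
Product: 2 3-methoxy-5-(methoxymethoxy)benzaldehyde
Conditions: MOMCl (1.5 eq), i-Pr2NEt (2 eq), CH2Cl2, 0 °C to rt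
Reagents that add atoms: chloromethyl methyl ether (MOMCl), COCCl
Why: O-alkylation (MOM protection) of the only OH gives the acid-labile group that later acts, together with OMe, as the ortho-director.

**Step 2**
Reactants: 2 3-methoxy-5-(methoxymethoxy)benzaldehyde; 3 (2-hydroxybenzyl)triphenylphosphonium bromide
Product: 5 2-{(E)-2-[3-methoxy-5-(methoxymethoxy)phenyl]ethenyl}phenol, via potassium 2-[(triphenyl-λ5-phosphanylidene)methyl]phenolate 4 (not isolated)
Conditions: 3 (1.15 eq), KOt-Bu (2.4 eq), THF, 0 °C to rt; then 2, rt to 50 °C; sat. aq NH4Cl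
Reagents that add atoms: none
Why: Wittig olefination with the phenoxide ylide made by double deprotonation of the salt, typically giving mainly the E alkene, whose geometry does not matter because it is hydrogenated next.

**Step 3**
Reactants: 5 2-{(E)-2-[3-methoxy-5-(methoxymethoxy)phenyl]ethenyl}phenol
Product: 6 2-{2-[3-methoxy-5-(methoxymethoxy)phenyl]ethyl}phenol
Conditions: H2 (1 atm), 10% Pd/C, EtOAc, rt
Reagents that add atoms: none
Why: Catalytic hydrogenation saturates the stilbene C=C without touching the aryl ethers, and removes an alkene that would undergo carbolithiation in step 4.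

**Step 4**
Reactants: 6 2-{2-[3-methoxy-5-(methoxymethoxy)phenyl]ethyl}phenol; 7 4-(methoxymethoxy)benzaldehyde
Product: 9 rac-2-[2-(4-{hydroxy[4-(methoxymethoxy)phenyl]methyl}-3-methoxy-5-(methoxymethoxy)phenyl)ethyl]phenol, via lithium 2-{2-[4-lithio-3-methoxy-5-(methoxymethoxy)phenyl]ethyl}phenolate 8 (not isolated)
Conditions: n-BuLi (2.3 eq), TMEDA, THF, 0 °C to rt, 1.5 h; then 7 (1.3 eq), −78 to 0 °C; sat. aq NH4Cl; product used crude or passed quickly through Et3N-treated silica
Reagents that add atoms: none
Why: Directed ortho-metalation, in which the first equivalent forms the lithium phenoxide (deactivating that ring) and the second removes the H flanked by OMe and OMOM as in 5-alkylresorcinol diethers, followed by 1,2-addition to the aldehyde to give a racemic carbinol that step 5 removes.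

**Step 5**
Reactants: 9 rac-2-[2-(4-{hydroxy[4-(methoxymethoxy)phenyl]methyl}-3-methoxy-5-(methoxymethoxy)phenyl)ethyl]phenol
Product: 11 5-[2-(2-hydroxyphenyl)ethyl]-2-[(4-hydroxyphenyl)methyl]-3-methoxyphenol, via 2-[2-(3-methoxy-5-(methoxymethoxy)-4-{[4-(methoxymethoxy)phenyl]methyl}phenyl)ethyl]phenol 10 (not isolated)
Conditions: Et3SiH (6 eq), TFA/CH2Cl2 (1:4), 0 °C 30 min, then rt 3–6 h; aq NaHCO3
Reagents that add atoms: none
Why: Ionic hydrogenation of the carbinol through a doubly benzylic, oxygen-stabilised cation, then TFA acidolysis of both aryl MOM ethers with excess silane reducing the released methoxymethyl cation to dimethyl ether; the aryl OMe is stable.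

**Compound list**
1 | 3-hydroxy-5-methoxybenzaldehyde | COc1cc(O)cc(C=O)c1 | starting material
2 | 3-methoxy-5-(methoxymethoxy)benzaldehyde | COCOc1cc(OC)cc(C=O)c1 | intermediate
3 | (2-hydroxybenzyl)triphenylphosphonium bromide | Oc1ccccc1C[P+](c1ccccc1)(c1ccccc1)c1ccccc1.[Br-] | starting material
4 | potassium 2-[(triphenyl-λ5-phosphanylidene)methyl]phenolate | [K+].[O-]c1ccccc1C=P(c1ccccc1)(c1ccccc1)c1ccccc1 | intermediate
5 | 2-{(E)-2-[3-methoxy-5-(methoxymethoxy)phenyl]ethenyl}phenol (E drawn; any Z isomer is carried on unseparated) | COCOc1cc(OC)cc(/C=C/c2ccccc2O)c1 | intermediate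
6 | 2-{2-[3-methoxy-5-(methoxymethoxy)phenyl]ethyl}phenol | COCOc1cc(OC)cc(CCc2ccccc2O)c1 | intermediate
7 | 4-(methoxymethoxy)benzaldehyde | COCOc1ccc(C=O)cc1 | starting material
8 | lithium 2-{2-[4-lithio-3-methoxy-5-(methoxymethoxy)phenyl]ethyl}phenolate | [Li]c1c(OC)cc(CCc2ccccc2O[Li])cc1OCOC | intermediate
9 | rac-2-[2-(4-{hydroxy[4-(methoxymethoxy)phenyl]methyl}-3-methoxy-5-(methoxymethoxy)phenyl)ethyl]phenol (racemic) | COCOc1ccc(C(O)c2c(OC)cc(CCc3ccccc3O)cc2OCOC)cc1 | intermediate
10 | 2-[2-(3-methoxy-5-(methoxymethoxy)-4-{[4-(methoxymethoxy)phenyl]methyl}phenyl)ethyl]phenol | COCOc1ccc(Cc2c(OC)cc(CCc3ccccc3O)cc2OCOC)cc1 | intermediate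
11 | 5-[2-(2-hydroxyphenyl)ethyl]-2-[(4-hydroxyphenyl)methyl]-3-methoxyphenol (achiral) | COc1cc(CCc2ccccc2O)cc(O)c1Cc1ccc(O)cc1 | target

**Total step count:** 5
**Longest linear sequence:** 5 (1 → 2 → 5 → 6 → 9 → 11; 3 and 7 are bought)

**Three steps most likely to fail, with fallbacks**

Step 4 is the highest risk. The dianion 8 may form incompletely or be poorly soluble, and the hindered carbinol 9 is acid-sensitive. The fallback sets out from 6 and replaces the dianion by a protected mono-anion. Silylation of 6 (TIPSCl, imidazole, DMF) gives triisopropyl(2-{2-[3-methoxy-5-(methoxymethoxy)phenyl]ethyl}phenoxy)silane F2, whose bulky OTIPS group neither consumes base nor directs metalation. n-BuLi/TMEDA (1.2 eq, THF, 0 °C) then gives [2-methoxy-6-(methoxymethoxy)-4-(2-{2-[tri(propan-2-yl)silyloxy]phenyl}ethyl)phenyl]lithium F3. Addition of 7 at −78 °C gives rac-[2-methoxy-6-(methoxymethoxy)-4-(2-{2-[tri(propan-2-yl)silyloxy]phenyl}ethyl)phenyl][4-(methoxymethoxy)phenyl]methanol F4. TBAF (THF, 0 °C) removes the silyl group and the sequence comes back to the route at 9.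

Step 5 carries three risks: Friedel–Crafts oligomerisation of the benzylic cation, reduction of a MOM ether to a methyl ether, and incomplete MOM cleavage. The fallback sets out from 9 and separates the two events; it makes no compound outside the list (F0). The doubly benzylic C–O bond is removed by catalytic hydrogenolysis (H2, Pd(OH)2/C, EtOH with a little AcOH), so no free cation and no silane are present while the MOM groups are still on. This rejoins the route at 10, now isolated. Compound 10 is then deprotected to 11 with catalytic conc. HCl in MeOH at 50 °C, where methanol traps the formaldehyde equivalent as dimethoxymethane.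

Step 2 may fail because the phenoxide ylide 4 can be sluggish or lose PPh3 to an o-quinone methide. The fallback sets out from 2 and forms the aryl–vinyl bond instead of the C=C bond. Methylenation of 2 (Ph3PCH3Br, KOt-Bu, THF, 0 °C) gives 1-ethenyl-3-methoxy-5-(methoxymethoxy)benzene F1. A Mizoroki–Heck arylation of F1 with 2-iodophenol (Pd(OAc)2, P(o-tol)3, Et3N, DMF, 100 °C) gives the E-stilbene and comes back to the route at 5.

**Further compounds**
F1 | step 2 | 1-ethenyl-3-methoxy-5-(methoxymethoxy)benzene | C=Cc1cc(OC)cc(OCOC)c1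
F2 | step 4 | triisopropyl(2-{2-[3-methoxy-5-(methoxymethoxy)phenyl]ethyl}phenoxy)silane | COCOc1cc(OC)cc(CCc2ccccc2O[Si](C(C)C)(C(C)C)C(C)C)c1
F3 | step 4 | [2-methoxy-6-(methoxymethoxy)-4-(2-{2-[tri(propan-2-yl)silyloxy]phenyl}ethyl)phenyl]lithium | [Li]c1c(OC)cc(CCc2ccccc2O[Si](C(C)C)(C(C)C)C(C)C)cc1OCOC
F4 | step 4 | rac-[2-methoxy-6-(methoxymethoxy)-4-(2-{2-[tri(propan-2-yl)silyloxy]phenyl}ethyl)phenyl][4-(methoxymethoxy)phenyl]methanol | COCOc1ccc(C(O)c2c(OC)cc(CCc3ccccc3O[Si](C(C)C)(C(C)C)C(C)C)cc2OCOC)cc1
F0 | step 5 | none | none
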